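**Assumptions.** Bicyclic compounds use daucane numbering: C1 = quaternary ring-fusion carbon bearing CH3, C2/C3 = cyclopentane CH2, C4 = carbon that becomes C(OH)iPr, C5 = ring-fusion CH, C6–C10 = remaining cycloheptane carbons (C6 next to C5, C10 next to C1), C14 = the one-carbon substituent on C8; β = face of the C1 methyl. "Trinor" means the isopropyl carbons are absent. Catalysts (the IDPi acid, L-fructose-derived Shi ketone, Grubbs II) are treated as reagents, not starting materials.

## Retrosynthetic overview

1. Ferugin ⇐ aryl-O-desilylation ⇐ Ti(III) epoxide-to-allylic-alcohol isomerisation (gives C8=CH2 and 9α-OH) ⇐ esterification of 8α,9α-epoxyjaeschkeanadiol at 6-OH.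
2. C4 carbinol ⇐ isopropyl-cerium addition to a trans-fused 4-ketone; H-5α and 6α-OH ⇐ one syn hydroboration of a bicyclic Δ5(6) allylic alcohol, anti to the angular methyl.
3. 8α,9α-Epoxide ⇐ Shi epoxidation of a bicyclic dienone; the epoxide also masks that olefin during the hydroboration.
4. Dienone (seven-membered ring, formed second) ⇐ dehydration ⇐ RCM (C8=C9) ⇐ Mukaiyama aldol (C5–C6) on a cyclopentanone enol silane.
5. Enol silane with the C1 quaternary stereocentre ⇐ new catalytic enantioselective Sakurai conjugate allylation of 3-methylcyclopent-2-enone (five-membered ring comes from the starting material).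

## Route

**Step 1**
Reactants: 1, 3-methylcyclopent-2-en-1-one; 2, allyltrimethylsilane
Product: 3, (R)-trimethyl{[3-methyl-3-(prop-2-en-1-yl)cyclopent-1-en-1-yl]oxy}silane
Conditions: 2 (2.5 equiv), confined chiral IDPi acid (3 mol%, antipode chosen for Si-face attack), toluene, −60 °C; Et3N quench; bulb-to-bulb distillation
Reagents that add atoms: allyltrimethylsilane, C=CC[Si](C)(C)C (reactant 2; supplies allyl and Me3Si)
Why: Proposed new method: an enantioselective Hosomi–Sakurai conjugate allylation under silylium counteranion-directed catalysis, in which the IDPi acid is silylated by 2 (loss of propene) to Me3Si+·IDPi−, O-silylation of 1 gives a siloxyallyl cation held in the chiral anion pocket, 2 attacks C3 on the Si face, and the β-silyl cation returns Me3Si+ to the anion, releasing the regiodefined enol silane and setting the quaternary centre (future C1, R); product self-Michael addition is disfavoured because the nucleophilic carbon of 3 is neopentyl; the closest known reactions are the racemic TiCl4-mediated or HNTf2-catalysed Sakurai conjugate allylation of β,β-disubstituted enones and IDPi-catalysed Mukaiyama–Michael and aldehyde Hosomi–Sakurai reactions.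

**Step 2**
Reactants: 4, 3-methylbut-3-en-1-ol
Product: 5, 3-methylbut-3-enal
Conditions: Dess–Martin periodinane, NaHCO3, CH2Cl2, 0 °C; filtered cold solution used directly
Reagents that add atoms: none
Why: Buffered Dess–Martin oxidation is non-basic, so the β,γ-unsaturated aldehyde does not isomerise to prenal.

**Step 3**
Reactants: 3; 5
Product: 6, (3R)-2-(1-hydroxy-3-methylbut-3-en-1-yl)-3-methyl-3-(prop-2-en-1-yl)cyclopentan-1-one (diastereomer mixture at C2 and C1′)
Conditions: BF3·OEt2 (1.1 equiv), CH2Cl2, −78 °C; aq. NaHCO3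
Reagents that add atoms: none (all atoms from 3 and 5; Me3Si is lost)
Why: Mukaiyama aldol at the regiodefined enol-silane carbon (C5, next to the quaternary centre) forms C5–C6; the C5/C6 configurations do not matter because both are erased in step 5.

**Step 4**
Reactants: 6
Product: 7, (3aR)-8-hydroxy-3a,6-dimethyl-3,3a,4,7,8,8a-hexahydroazulen-1(2H)-one (= (1R)-6-hydroxy-11,12,13-trinordauc-8-en-4-one, C5/C6 mixture)
Conditions: Grubbs II (5 mol%), CH2Cl2 (5 mM), 40 °C
Reagents that add atoms: none (ethylene lost)
Why: Ring-closing metathesis of the allyl and methallyl olefins closes the seven-membered ring as the trisubstituted C8=C9 alkene; either C5 epimer can cyclise.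

**Step 5**
Reactants: 7
Product: 8, (3aR)-3a,6-dimethyl-3,3a,4,7-tetrahydroazulen-1(2H)-one (= (1R)-11,12,13-trinordauca-5,8-dien-4-one)
Conditions: MsCl, Et3N, CH2Cl2, −20 → 0 °C
Reagents that add atoms: none
Why: Mesylation and E1cB β-elimination of the β-hydroxy ketone can only give the ring-constrained C5=C6 enone, so all diastereomers of 7 converge on one dienone.

**Step 6**
Reactants: 8
Product: 9, (1R,8R,9S)-8α,9α-epoxy-11,12,13-trinordauc-5-en-4-one
Conditions: L-fructose-derived (ent-)Shi ketone (30 mol%), Oxone, K2CO3, Bu4NHSO4, MeCN/DMM–aq. borate buffer (pH 10.5), 0 °C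
Reagents that add atoms: Oxone (potassium peroxymonosulfate), OOS(=O)(=O)[O-].[K+]
Why: Shi asymmetric epoxidation; the electrophilic dioxirane reacts only with the electron-rich trisubstituted C8=C9 (the enone olefin is inert), and the L-series ketone is predicted by the spiro transition-state model to deliver oxygen to the α face (opposite the angular methyl), setting C8 (R) and C9 (S).

**Step 7**
Reactants: 9
Product: 10, (1R,4S,8R,9S)-8α,9α-epoxy-11,12,13-trinordauc-5-en-4β-ol
Conditions: NaBH4, CeCl3·7H2O, MeOH, −40 °C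
Reagents that add atoms: none
Why: Luche 1,2-reduction with hydride entering anti to the pseudo-axial C1 methyl gives the 4β-allylic alcohol; this centre is re-oxidised in step 10, and the epoxide is untouched.

**Step 8**
Reactants: 10
Product: 11, (1R,4S,5R,6S,8R,9S)-8α,9α-epoxy-11,12,13-trinordaucane-4β,6α-diol (5α-H, trans-fused)
Conditions: BH3·THF (3 equiv), THF, 0 °C → rt; then 3 M NaOH, 30% H2O2, 0 °C
Reagents that add atoms: hydrogen peroxide, OO
Why: Hydroboration–oxidation adds H and B syn across C5=C6 from the α face, anti to the adjacent angular methyl and the 4β-O–B group (the same bias that gives 5α,6α products from Δ5-steroids), with boron on the less substituted C6; this sets H-5α and 6α-OH together, and no other C=C is present.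

**Step 9**
Reactants: 11
Product: 12, (1R,4S,5R,6S,8R,9S)-8α,9α-epoxy-6α-(triethylsilyloxy)-11,12,13-trinordaucan-4β-ol
Conditions: Et3SiCl (1.05 equiv), imidazole, CH2Cl2, −40 °C
Reagents that add atoms: chlorotriethylsilane, CC[Si](Cl)(CC)CC
Why: Selective silylation of the more accessible 6α-OH; the 4β-OH is 1,3-syn to the angular methyl on the cyclopentane and reacts much more slowly.

**Step 10**
Reactants: 12
Product: 13, (1R,5S,6S,8R,9S)-8α,9α-epoxy-6α-(triethylsilyloxy)-11,12,13-trinordaucan-4-one
Conditions: Dess–Martin periodinane, NaHCO3, CH2Cl2, 0 °C → rt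
Reagents that add atoms: none
Why: Neutral Dess–Martin oxidation of the remaining secondary alcohol gives the ketone without epimerising C5 or eliminating the β-silyloxy group.

**Step 11**
Reactants: 13
Product: 14, (1R,4R,5S,6S,8R,9S)-8α,9α-epoxy-6α-(triethylsilyloxy)daucan-4β-ol
Conditions: iPrMgCl (3 equiv), anhydrous CeCl3 (3.3 equiv), THF, −78 → −40 °C
Reagents that add atoms: isopropylmagnesium chloride, CC(C)[Mg]Cl
Why: Organocerium (Imamoto) 1,2-addition is non-basic, so enolisation and β-elimination are suppressed, and attack on the α face (anti to the adjacent C5–C6 bond and the 1,3-related angular methyl) gives the 4β-tertiary alcohol (C4 R).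

**Step 12**
Reactants: 14
Product: 15, (1R,4R,5S,6S,8R,9S)-8α,9α-epoxydaucane-4β,6α-diol (8α,9α-epoxyjaeschkeanadiol)
Conditions: TBAF, THF, 0 °C
Reagents that add atoms: none
Why: Fluoride cleavage of the TES ether; the trisubstituted epoxide and tertiary alcohol are inert.

**Step 13**
Reactants: 16, 4-hydroxybenzoic acid
Product: 17, 4-[(tert-butyldimethylsilyl)oxy]benzoic acid
Conditions: TBSCl (2.2 equiv), imidazole, DMF, rt; then K2CO3, THF/MeOH/H2O, rt; acidify to pH 4
Reagents that add atoms: tert-butyldimethylsilyl chloride, CC(C)(C)[Si](C)(C)Cl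
Why: Bis-silylation followed by selective cleavage of the labile silyl ester leaves the phenol protected as its TBS ether.

**Step 14**
Reactants: 15; 17
Product: 18, 8α,9α-epoxyjaeschkeanadiol 6-O-{4-[(tert-butyldimethylsilyl)oxy]benzoate}
Conditions: 17 (1.5 equiv), EDC·HCl, DMAP, CH2Cl2, rt → 40 °C
Reagents that add atoms: none (acyl group from reactant 17)
Why: Steglich esterification acylates only the secondary 6-OH, since the 4-OH is tertiary and hindered; no stereocentre is touched.

**Step 15**
Reactants: 18
Product: 19, O-TBS-ferugin (9α-hydroxy-8(14)-ene, phenol still silylated)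
Conditions: Cp2TiCl2 (2.5 equiv), Mn dust, THF, rt (Cp2TiCl formed in situ); aq. NaH2PO4
Reagents that add atoms: none
Why: Titanocene(III)-mediated epoxide-to-allylic-alcohol isomerisation: homolysis of C8–O gives the tertiary C8 radical, which is trapped by a second Cp2TiCl and undergoes β-hydride elimination preferentially from the unhindered methyl to give C8=C14, while the C9–O bond (9α, S) is never broken.

**Step 16**
Reactants: 19
Product: 20, ferugin
Conditions: KHF2, MeOH, rt
Reagents that add atoms: none
Why: Mild fluoride desilylation removes the aryl TBS ether selectively; the hindered secondary benzoate and the allylic alcohol are stable.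

## Compound list

1 | 3-methylcyclopent-2-en-1-one | CC1=CC(=O)CC1 | starting material
2 | allyltrimethylsilane | C=CC[Si](C)(C)C | starting material
3 | (R)-trimethyl{[3-methyl-3-(prop-2-en-1-yl)cyclopent-1-en-1-yl]oxy}silane | C=CC[C@@]1(C)CCC(O[Si](C)(C)C)=C1 | intermediate
4 | 3-methylbut-3-en-1-ol | C=C(C)CCO | starting material
5 | 3-methylbut-3-enal | C=C(C)CC=O | intermediate
6 | (3R)-2-(1-hydroxy-3-methylbut-3-en-1-yl)-3-methyl-3-(prop-2-en-1-yl)cyclopentan-1-one (mixture at C2/C1′) | C=CC[C@@]1(C)CCC(=O)C1C(O)CC(C)=C | intermediate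
7 | (3aR)-8-hydroxy-3a,6-dimethyl-3,3a,4,7,8,8a-hexahydroazulen-1(2H)-one (mixture at C8/C8a) | C[C@]12CCC(=O)C1C(O)CC(C)=CC2 | intermediate
8 | (3aR)-3a,6-dimethyl-3,3a,4,7-tetrahydroazulen-1(2H)-one | C[C@]12CCC(=O)C1=CCC(C)=CC2 | intermediate
9 | (1R,8R,9S)-8α,9α-epoxy-11,12,13-trinordauc-5-en-4-one | C[C@]12CCC(=O)C1=CC[C@@]3(C)O[C@H]3C2 | intermediate
10 | (1R,4S,8R,9S)-8α,9α-epoxy-11,12,13-trinordauc-5-en-4β-ol | C[C@]12CC[C@H](O)C1=CC[C@@]3(C)O[C@H]3C2 | intermediate
11 | (1R,4S,5R,6S,8R,9S)-8α,9α-epoxy-11,12,13-trinordaucane-4β,6α-diol | C[C@]12CC[C@H](O)[C@@H]1[C@@H](O)C[C@@]3(C)O[C@H]3C2 | intermediate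
12 | (1R,4S,5R,6S,8R,9S)-8α,9α-epoxy-6α-(triethylsilyloxy)-11,12,13-trinordaucan-4β-ol | C[C@]12CC[C@H](O)[C@@H]1[C@@H](O[Si](CC)(CC)CC)C[C@@]3(C)O[C@H]3C2 | intermediate
13 | (1R,5S,6S,8R,9S)-8α,9α-epoxy-6α-(triethylsilyloxy)-11,12,13-trinordaucan-4-one | C[C@]12CCC(=O)[C@@H]1[C@@H](O[Si](CC)(CC)CC)C[C@@]3(C)O[C@H]3C2 | intermediate
14 | (1R,4R,5S,6S,8R,9S)-8α,9α-epoxy-6α-(triethylsilyloxy)daucan-4β-ol | C[C@]12CC[C@@](O)(C(C)C)[C@@H]1[C@@H](O[Si](CC)(CC)CC)C[C@@]3(C)O[C@H]3C2 | intermediate
15 | (1R,4R,5S,6S,8R,9S)-8α,9α-epoxydaucane-4β,6α-diol | C[C@]12CC[C@@](O)(C(C)C)[C@@H]1[C@@H](O)C[C@@]3(C)O[C@H]3C2 | intermediate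
16 | 4-hydroxybenzoic acid | OC(=O)c1ccc(O)cc1 | starting material
17 | 4-[(tert-butyldimethylsilyl)oxy]benzoic acid | OC(=O)c1ccc(O[Si](C)(C)C(C)(C)C)cc1 | intermediate
18 | 8α,9α-epoxydaucane-4β,6α-diol 6-O-{4-[(tert-butyldimethylsilyl)oxy]benzoate} | C[C@]12CC[C@@](O)(C(C)C)[C@@H]1[C@@H](OC(=O)c4ccc(O[Si](C)(C)C(C)(C)C)cc4)C[C@@]3(C)O[C@H]3C2 | intermediate
19 | O-TBS-ferugin: (1R,4R,5S,6S,9S)-4β,9α-dihydroxydauc-8(14)-en-6α-yl 4-[(tert-butyldimethylsilyl)oxy]benzoate | C=C1C[C@H](OC(=O)c2ccc(O[Si](C)(C)C(C)(C)C)cc2)[C@@H]2[C@](C)(CC[C@@]2(O)C(C)C)C[C@@H]1O | intermediate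
20 | ferugin: (1R,4R,5S,6S,9S)-4β,9α-dihydroxydauc-8(14)-en-6α-yl 4-hydroxybenzoate | C=C1C[C@H](OC(=O)c2ccc(O)cc2)[C@@H]2[C@](C)(CC[C@@]2(O)C(C)C)C[C@@H]1O | target

## Summary

Total steps: 16. Longest linear sequence: 14 (steps 1, 3–12, 14–16).

Three steps most likely to fail, with fallbacks:

- **Step 1 (proposed new enantioselective Sakurai conjugate allylation).** Fallback with known chemistry: make the same enol silane 3 by chiral NHC–Cu-catalysed asymmetric conjugate addition of Me3Al to 3-allylcyclopent-2-en-1-one (from 3-ethoxycyclopent-2-en-1-one and allylMgBr, then H3O+), trapping the aluminium enolate with TMSOTf. The quaternary centre is then made by C–CH3 rather than C–allyl bond formation.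
- **Step 8 (α-face hydroboration in the presence of the epoxide).** Fallback: abandon hydroboration and start from enone 9. Weitz–Scheffer epoxidation (H2O2/NaOH, α face) followed by SmI2 reduction of the α,β-epoxy ketone gives the 6α-hydroxy-4-ketone; the trans ring fusion is set by enolate protonation or equilibration, and silylation gives 13. This also bypasses steps 7, 9 and 10.
- **Step 11 (isopropyl addition to a hindered, enolisable ketone).** Fallback: add the sp2 nucleophile isopropenylmagnesium bromide/CeCl3 (no β-hydride, smaller), then hydrogenate the isopropenyl group (H2, Wilkinson's catalyst) to reach 14. No other C=C is present at that stage and the epoxide is inert.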